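**Plan**

1. Retrosynthetic cuts, in order: the two O–Si bonds; the aryl ether bond from the spiro-carbon oxygen to naphthalene C8 (closes the naphtho[1,8-bc]furan); the C3–C1 bond between lactam and naphthalene (the N2–C3 bond then forms by itself once C3 is a ketone); the amide bond. Labels: the lactam is numbered as isoindolin-1-one (C3 = hemiaminal/spiro carbon, C4 = methoxy carbon); the naphthalene has C1 on C3, oxygen on C2, methyl on C6, and C8 as the peri carbon.
2. Forward order: a silyl-protected benzamide and a silyl-protected naphthaldehyde are made separately, joined by ortho-lithiation/addition and oxidised. The lactam ring (3-hydroxyisoindolin-1-one) closes first, the furan ring last, and fluoride then frees both hydroxyls.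
3. Enabling feature: the hemiaminal carbon C3 (bonded to O, N2, the benzo ring and naphthalene C1) loses its configuration by reversible opening of the N2–C3 bond to the 2-aroylbenzamide. Its oxygen lies over the peri C8–H, the only C–H it can hand to palladium, because lactam C4 (OMe) and naphthalene C2 (OSi) are blocked.
4. Stereochemistry: the single stereocentre (the spiro carbon) comes from this ring closure run as a dynamic kinetic resolution under a chiral amino acid ligand on palladium. Everything before is achiral or racemic, and nothing afterwards touches the centre.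

Key step: step 7

Assumption: the sense of asymmetric induction in step 7 cannot be predicted, so the antipode of the amino acid ligand (D or L, both catalogue compounds) that leads to the required configuration is to be fixed by experiment.

**Route**

Step 1
Reactants: 1 2-aminoethanol; 2 3-methoxybenzoyl chloride
Product: 3 N-(2-hydroxyethyl)-3-methoxybenzamide
Conditions: aq. NaOH, CH2Cl2/H2O, 0 °C to rt
Reagents that add atoms: none
Why: Schotten–Baumann acylation, in which the amine of 1 is far more nucleophilic than its hydroxyl, so the acid chloride should give the amide only.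

Step 2
Reactants: 3 N-(2-hydroxyethyl)-3-methoxybenzamide
Product: 4 N-[2-(tert-butyldiphenylsilyloxy)ethyl]-3-methoxybenzamide
Conditions: TBDPSCl, imidazole, CH2Cl2, 0 °C to rt
Reagents that add atoms: tert-butyl(chloro)diphenylsilane, CC(C)(C)[Si](Cl)(c1ccccc1)c1ccccc1
Why: Imidazole-promoted silylation of a primary alcohol; the tert-butyldiphenylsilyl ether is chosen because it should withstand s-BuLi and the acetic acid set free in step 7 and should keep this oxygen from adding to C3.

Step 3
Reactants: 5 6-methylnaphthalen-2-ol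
Product: 6 2-hydroxy-6-methyl-1-naphthaldehyde
Conditions: MgCl2, Et3N, paraformaldehyde, MeCN, reflux; aq. HCl work-up
Reagents that add atoms: formaldehyde (as paraformaldehyde), C=O
Why: Magnesium-mediated ortho-formylation of a phenol with paraformaldehyde (Casnati–Skattebøl reaction) is specific for the position next to the hydroxyl, which in a 2-naphthol is C1, the most electron-rich carbon.

Step 4
Reactants: 6 2-hydroxy-6-methyl-1-naphthaldehyde
Product: 7 6-methyl-2-(triisopropylsilyloxy)-1-naphthaldehyde
Conditions: TIPSOTf, 2,6-lutidine, CH2Cl2, 0 °C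
Reagents that add atoms: triisopropylsilyl trifluoromethanesulfonate, CC(C)[Si](OS(=O)(=O)C(F)(F)F)(C(C)C)C(C)C
Why: Silylation of the hydrogen-bonded naphthol with a silyl triflate; the bulky triisopropylsilyl ether should shield the naphthol from the hypervalent iodine oxidant of step 7 and is cleaved by fluoride at the end.

Step 5
Reactants: 4 N-[2-(tert-butyldiphenylsilyloxy)ethyl]-3-methoxybenzamide; 7 6-methyl-2-(triisopropylsilyloxy)-1-naphthaldehyde
Product: 9 rac-N-[2-(tert-butyldiphenylsilyloxy)ethyl]-2-{hydroxy[6-methyl-2-(triisopropylsilyloxy)naphthalen-1-yl]methyl}-3-methoxybenzamide, via dilithiated benzamide 8 (not isolated)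
Conditions: 4, s-BuLi (2.2 equiv), TMEDA, THF, −78 °C; then 7, −78 °C; AcOH/THF quench at −78 °C
Reagents that add atoms: none
Why: Directed ortho-metalation, in which the lithium amidate and the methoxy group jointly direct s-BuLi to the ring carbon between them and the aryllithium 8 adds to the non-enolisable aldehyde 7 (quenched cold so that the silyl group does not migrate to the new alkoxide); the carbinol stereocentre forms without control and is removed in step 6.

Step 6
Reactants: 9 rac-N-[2-(tert-butyldiphenylsilyloxy)ethyl]-2-{hydroxy[6-methyl-2-(triisopropylsilyloxy)naphthalen-1-yl]methyl}-3-methoxybenzamide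
Product: 11 rac-3-hydroxy-4-methoxy-3-[6-methyl-2-(triisopropylsilyloxy)naphthalen-1-yl]-2-[2-(tert-butyldiphenylsilyloxy)ethyl]isoindolin-1-one, via keto amide 10 (not isolated)
Conditions: Dess–Martin periodinane, NaHCO3, CH2Cl2, 0 °C to rt
Reagents that add atoms: none
Why: Dess–Martin oxidation of the diaryl carbinol should give ketone 10, which is captured by the neighbouring secondary amide nitrogen to give the five-membered hydroxylactam 11 (ring–chain tautomerism); C3 forms racemic and stays labile, which is what step 7 exploits.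

Step 7
Reactants: 11 rac-3-hydroxy-4-methoxy-3-[6-methyl-2-(triisopropylsilyloxy)naphthalen-1-yl]-2-[2-(tert-butyldiphenylsilyloxy)ethyl]isoindolin-1-one
Product: 13 (S)-2-[2-(tert-butyldiphenylsilyloxy)ethyl]-7-methoxy-7'-methyl-3'-(triisopropylsilyloxy)spiro[isoindoline-1,2'-naphtho[1,8-bc]furan]-3-one, via oxapalladacycle 12 (not isolated)
Conditions: Pd(OAc)2 (10 mol%), N-Boc-isoleucine (20 mol%; the antipode that gives the (S) product), PhI(OAc)2 (1.5 equiv), Li2CO3 (1.5 equiv), C6F6, 70 °C
Reagents that add atoms: none
Why: Proposed new method: the alkoxide of hydroxylactam 11 binds divalent palladium that carries the N-Boc amino acid as a bidentate ligand, the peri hydrogen on naphthalene C8 is removed in a concerted metalation–deprotonation to give the six-membered oxapalladacycle 12, PhI(OAc)2 oxidises 12 to tetravalent palladium and C8–O reductive elimination releases 13 and divalent palladium. The closest known reaction type is the hydroxyl-directed C–H activation/C–O cyclisation of tertiary alcohols to dihydrobenzofurans under Pd(OAc)2/PhI(OAc)2, and N-protected amino acid ligands are known to render palladium C–H cleavage enantioselective and to resolve racemates whose stereocentre bears the directing atom, but none of this has been shown for a hemiaminal hydroxyl, for a peri C–H bond or as a dynamic resolution. The furan ring (O, C3, naphthalene C1, C8a, C8) closes by C–O reductive elimination out of the six-membered palladacycle, that is, a five-membered ring formed across the peri positions with only acenaphthene-like strain. The C3 stereocentre is selected, not created: under the carbonate/acetate buffer the two enantiomers of the reactant 11 equilibrate by ring–chain tautomerism through the stereocentre-free open keto amide 10 already met in step 6, the chiral ligand makes C–H cleavage faster for one alkoxide, and after O-arylation the N2–C3 bond can no longer open, so the configuration is fixed in 13. The step needs site selectivity and a racemisation faster than C–H cleavage; the substrate secures the first because C4 of the lactam (OMe) and C2 of the naphthalene (OSi) are blocked and only C8–H can reach palladium through a six-membered ring, and the second through the ease of ring–chain tautomerism of 3-aryl-3-hydroxyisoindolin-1-ones.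

Step 8
Reactants: 13 (S)-2-[2-(tert-butyldiphenylsilyloxy)ethyl]-7-methoxy-7'-methyl-3'-(triisopropylsilyloxy)spiro[isoindoline-1,2'-naphtho[1,8-bc]furan]-3-one
Product: 14 (R)-3'-hydroxy-2-(2-hydroxyethyl)-7-methoxy-7'-methylspiro[isoindoline-1,2'-naphtho[1,8-bc]furan]-3-one
Conditions: TBAF, AcOH (1:1), THF, 0 °C to rt
Reagents that add atoms: none
Why: Fluoride cleavage of both silyl ethers, buffered with acetic acid so that the medium is neither acidic enough to ionise the N,O-ketal nor basic enough to open it through the naphthoxide, should leave the stereocentre untouched; the descriptor changes from S to R only because O–Si outranks O–CH3 in 13.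

**Compound list**

1 | 2-aminoethanol | NCCO | starting material
2 | 3-methoxybenzoyl chloride | COc1cccc(C(=O)Cl)c1 | starting material
3 | N-(2-hydroxyethyl)-3-methoxybenzamide | COc1cccc(C(=O)NCCO)c1 | intermediate
4 | N-[2-(tert-butyldiphenylsilyloxy)ethyl]-3-methoxybenzamide | COc1cccc(C(=O)NCCO[Si](c2ccccc2)(c2ccccc2)C(C)(C)C)c1 | intermediate
5 | 6-methylnaphthalen-2-ol | Cc1ccc2cc(O)ccc2c1 | starting material
6 | 2-hydroxy-6-methyl-1-naphthaldehyde | Cc1ccc2c(C=O)c(O)ccc2c1 | intermediate
7 | 6-methyl-2-(triisopropylsilyloxy)-1-naphthaldehyde | Cc1ccc2c(C=O)c(O[Si](C(C)C)(C(C)C)C(C)C)ccc2c1 | intermediate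
8 | dilithiated benzamide: N-lithio-2-lithio-N-[2-(tert-butyldiphenylsilyloxy)ethyl]-3-methoxybenzamide (not isolated) | COc1cccc(C(=O)N([Li])CCO[Si](c2ccccc2)(c2ccccc2)C(C)(C)C)c1[Li] | intermediate
9 | rac-N-[2-(tert-butyldiphenylsilyloxy)ethyl]-2-{hydroxy[6-methyl-2-(triisopropylsilyloxy)naphthalen-1-yl]methyl}-3-methoxybenzamide | COc1cccc(C(=O)NCCO[Si](c2ccccc2)(c2ccccc2)C(C)(C)C)c1C(O)c1c(O[Si](C(C)C)(C(C)C)C(C)C)ccc2cc(C)ccc12 | intermediate
10 | keto amide: N-[2-(tert-butyldiphenylsilyloxy)ethyl]-3-methoxy-2-[6-methyl-2-(triisopropylsilyloxy)-1-naphthoyl]benzamide (not isolated) | COc1cccc(C(=O)NCCO[Si](c2ccccc2)(c2ccccc2)C(C)(C)C)c1C(=O)c1c(O[Si](C(C)C)(C(C)C)C(C)C)ccc2cc(C)ccc12 | intermediate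
11 | rac-3-hydroxy-4-methoxy-3-[6-methyl-2-(triisopropylsilyloxy)naphthalen-1-yl]-2-[2-(tert-butyldiphenylsilyloxy)ethyl]isoindolin-1-one | COc1cccc2c1C(O)(c1c(O[Si](C(C)C)(C(C)C)C(C)C)ccc3cc(C)ccc13)N(CCO[Si](c1ccccc1)(c1ccccc1)C(C)(C)C)C2=O | intermediate
12 | oxapalladacycle of divalent palladium (Pd bonded to the C3 oxygen and to naphthalene C8, configured at C3 as in 13; the amino acid ligand is left out of the SMILES; not isolated) | COc1cccc2c1[C@@]1(O[Pd]c3cc(C)cc4ccc(O[Si](C(C)C)(C(C)C)C(C)C)c1c34)N(CCO[Si](c1ccccc1)(c1ccccc1)C(C)(C)C)C2=O | intermediate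
13 | (S)-2-[2-(tert-butyldiphenylsilyloxy)ethyl]-7-methoxy-7'-methyl-3'-(triisopropylsilyloxy)spiro[isoindoline-1,2'-naphtho[1,8-bc]furan]-3-one | COc1cccc2c1[C@@]1(Oc3cc(C)cc4ccc(O[Si](C(C)C)(C(C)C)C(C)C)c1c34)N(CCO[Si](c1ccccc1)(c1ccccc1)C(C)(C)C)C2=O | intermediate
14 | (R)-3'-hydroxy-2-(2-hydroxyethyl)-7-methoxy-7'-methylspiro[isoindoline-1,2'-naphtho[1,8-bc]furan]-3-one | COc1cccc2c1[C@@]1(Oc3cc(C)cc4ccc(O)c1c34)N(CCO)C2=O | target

**Count and risks**

Total step count: 8. Longest linear sequence: 6 steps (5 → 6 → 7 → 9 → 11 → 13 → 14); the benzamide branch (1 + 2 → 3 → 4) joins at step 5 and is equally long.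

Steps most likely to fail:

1. Step 7 (Proposed new method). The crowded, weakly donating hemiaminal alkoxide may fail to deliver palladium to C8–H, or acetoxylation may compete with ring closure. Racemisation of 11 may also be slower than C–H cleavage, so that the step stops as a simple kinetic resolution, and the acetic acid formed may ionise the N,O-ketal and erode the enantiomeric purity of 13. The fallback uses known reaction types only, sets out from aldehyde 7 and returns at 13. Aldehyde-directed peri-bromination of 7 (Pd(OAc)2 cat., N-bromosuccinimide, 1,2-dichloroethane, 80 °C; C2 is blocked) should give 8-bromo-6-methyl-2-(triisopropylsilyloxy)-1-naphthaldehyde F1. Addition of dilithiated benzamide 8 as in step 5 should give the bromo carbinol rac-N-[2-(tert-butyldiphenylsilyloxy)ethyl]-2-{[8-bromo-6-methyl-2-(triisopropylsilyloxy)naphthalen-1-yl](hydroxy)methyl}-3-methoxybenzamide F2. Dess–Martin oxidation as in step 6 should give the bromo hydroxylactam rac-3-[8-bromo-6-methyl-2-(triisopropylsilyloxy)naphthalen-1-yl]-3-hydroxy-4-methoxy-2-[2-(tert-butyldiphenylsilyloxy)ethyl]isoindolin-1-one F3. Intramolecular Buchwald–Hartwig C–O coupling of the tertiary hydroxyl with the C8 bromide (Pd2(dba)3, racemic 2-(di-tert-butylphosphino)-1,1'-binaphthyl, Cs2CO3, toluene, 80 °C) forms the same O–C8 bond and should give the racemic bis-silyl spiro compound rac-2-[2-(tert-butyldiphenylsilyloxy)ethyl]-7-methoxy-7'-methyl-3'-(triisopropylsilyloxy)spiro[isoindoline-1,2'-naphtho[1,8-bc]furan]-3-one F4. Preparative chromatography on a chiral stationary phase then delivers 13.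

2. Step 5. The doubly ortho-substituted aryllithium may add slowly to the crowded aldehyde, and the triisopropylsilyl group may migrate from the naphthol oxygen to the new alkoxide and then be lost with elimination. The fallback forms the C3–C1 bond by electrophilic substitution of the free naphthol instead; it sets out from 4 and 5 and returns at 11. Lithiation of 4 as in step 5 but with a DMF quench should give 3-hydroxy-4-methoxy-2-[2-(tert-butyldiphenylsilyloxy)ethyl]isoindolin-1-one F5. Acid-catalysed N-acyliminium Friedel–Crafts (Betti-type) alkylation of 5 at C1 (TsOH cat., CH2Cl2) should give rac-3-(2-hydroxy-6-methylnaphthalen-1-yl)-4-methoxy-2-[2-(tert-butyldiphenylsilyloxy)ethyl]isoindolin-1-one F6. Silylation (TIPSOTf, 2,6-lutidine) should give rac-4-methoxy-3-[6-methyl-2-(triisopropylsilyloxy)naphthalen-1-yl]-2-[2-(tert-butyldiphenylsilyloxy)ethyl]isoindolin-1-one F7. Deprotonation at C3 and oxygenation (KN(SiMe3)2, THF, −78 °C; O2; P(OEt)3) should then give 11.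

3. Step 6. Oxidation of the crowded diaryl carbinol may be slow, and traces of acid may drive lactonisation to the phthalide with loss of the amine side chain. The fallback reaches the ketone level in the C–C bond-forming event itself; it sets out from 7 and returns at 11. Pinnick oxidation of 7 (NaClO2, NaH2PO4, 2-methyl-2-butene, t-BuOH/H2O) should give 6-methyl-2-(triisopropylsilyloxy)-1-naphthoic acid F8. Neutral chlorination with 1-chloro-N,N,2-trimethylprop-1-en-1-amine should give 6-methyl-2-(triisopropylsilyloxy)-1-naphthoyl chloride F9. Acylation of dilithiated benzamide 8 at −78 °C should then give 11 directly, because the ketone is captured at once by the neighbouring lithium amidate as the alkoxide of 11, which also prevents a second addition.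

**Further compounds**

F1 | step 7 | 8-bromo-6-methyl-2-(triisopropylsilyloxy)-1-naphthaldehyde | Cc1cc(Br)c2c(C=O)c(O[Si](C(C)C)(C(C)C)C(C)C)ccc2c1
F2 | step 7 | rac-N-[2-(tert-butyldiphenylsilyloxy)ethyl]-2-{[8-bromo-6-methyl-2-(triisopropylsilyloxy)naphthalen-1-yl](hydroxy)methyl}-3-methoxybenzamide | COc1cccc(C(=O)NCCO[Si](c2ccccc2)(c2ccccc2)C(C)(C)C)c1C(O)c1c(O[Si](C(C)C)(C(C)C)C(C)C)ccc2cc(C)cc(Br)c12
F3 | step 7 | rac-3-[8-bromo-6-methyl-2-(triisopropylsilyloxy)naphthalen-1-yl]-3-hydroxy-4-methoxy-2-[2-(tert-butyldiphenylsilyloxy)ethyl]isoindolin-1-one | COc1cccc2c1C(O)(c1c(O[Si](C(C)C)(C(C)C)C(C)C)ccc3cc(C)cc(Br)c13)N(CCO[Si](c1ccccc1)(c1ccccc1)C(C)(C)C)C2=O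
F4 | step 7 | rac-2-[2-(tert-butyldiphenylsilyloxy)ethyl]-7-methoxy-7'-methyl-3'-(triisopropylsilyloxy)spiro[isoindoline-1,2'-naphtho[1,8-bc]furan]-3-one | COc1cccc2c1C1(Oc3cc(C)cc4ccc(O[Si](C(C)C)(C(C)C)C(C)C)c1c34)N(CCO[Si](c1ccccc1)(c1ccccc1)C(C)(C)C)C2=O
F5 | step 5 | 3-hydroxy-4-methoxy-2-[2-(tert-butyldiphenylsilyloxy)ethyl]isoindolin-1-one | COc1cccc2c1C(O)N(CCO[Si](c1ccccc1)(c1ccccc1)C(C)(C)C)C2=O
F6 | step 5 | rac-3-(2-hydroxy-6-methylnaphthalen-1-yl)-4-methoxy-2-[2-(tert-butyldiphenylsilyloxy)ethyl]isoindolin-1-one | COc1cccc2c1C(c1c(O)ccc3cc(C)ccc13)N(CCO[Si](c1ccccc1)(c1ccccc1)C(C)(C)C)C2=O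
F7 | step 5 | rac-4-methoxy-3-[6-methyl-2-(triisopropylsilyloxy)naphthalen-1-yl]-2-[2-(tert-butyldiphenylsilyloxy)ethyl]isoindolin-1-one | COc1cccc2c1C(c1c(O[Si](C(C)C)(C(C)C)C(C)C)ccc3cc(C)ccc13)N(CCO[Si](c1ccccc1)(c1ccccc1)C(C)(C)C)C2=O
F8 | step 6 | 6-methyl-2-(triisopropylsilyloxy)-1-naphthoic acid | Cc1ccc2c(C(=O)O)c(O[Si](C(C)C)(C(C)C)C(C)C)ccc2c1
F9 | step 6 | 6-methyl-2-(triisopropylsilyloxy)-1-naphthoyl chloride | Cc1ccc2c(C(=O)Cl)c(O[Si](C(C)C)(C(C)C)C(C)C)ccc2c1
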